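All runs were computed for an exercise; scatter was added.

How far does the free monomer go in 2.0 h at 0.2 mol% initiator, and how long are the chains begun by then?

| flask | free monomer | initiator | remark | time |
|---|---|---|---|---|
| teal | 2 M | 0.28 mol% | run made earlier |  |
| violet | 2 M | 0.44 mol% | run made earlier |  |
| flask | 2.0 M | 0.2 mol% |  | 2.0 h |

- teal (time / min: monomer in chains / %, free monomer / %): 4.00: 91.7, 7.6; 12.0: 91.7, 7.8; 20.0: 90.0, 8.1; 30.0: 89.8, 7.4; 40.0: 88.7, 7.8; 60.0: 87.0, 7.6; 80.0: 85.7, 7.9
- violet (time / min: monomer in chains / %, free monomer / %): 4.00: 92.1, 7.9; 12.0: 91.1, 8.1; 20.0: 90.4, 8.2; 30.0: 89.7, 7.6; 40.0: 88.5, 7.9; 60.0: 87.1, 7.5; 80.0: 85.7, 7.4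

(scatter of a reading: 0.3 percentage points)

- average number of monomer units in a chain (chains begun, living or dead) at 2.0 h
- part of the free monomer that has reacted at 2.0 h

- the average divides the monomer in chains by the number of chains begun, living and dead together
- the numbers in the tables scatter with a standard deviation of 0.3 percentage points
- the earlier runs do not show the number of chains; that part of a forecast is a guess

I turn the question round: what would have to be true for this flask to stop anywhere but where the earlier runs stop? I see two ways: the stopping level moves with the initiator, or this flask needs longer than 2.0 h to reach it.

The tables speak against the first. Free monomer averages 7.74% of the charge in the teal run and 7.80% in the violet run, a gap smaller than the scatter of one reading, though the loadings differ by a factor of 1.57. So I take the mean, 7.77%, and multiply by the charge to get the plateau level, the free monomer left standing beside the chains, 0.155 M, which I read, with the scatter of the tables, as the equilibrium monomer concentration. Divided by the charge of a flask charged above it and standing on its plateau, it gives the fraction left free.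

Against the second, the teal run is on the plateau at its first reading, 4.00 min. If I let that time grow as one over the loading, I estimate this flask there by 5.60 min, far less than 2.0 h. My reckoning for this flask is therefore 92.2% reacted. The chain count cannot be read from the runs.

The forecast says 92.3% reacted and a dp of 420, reasoning that “It is the same at 0.28 and 0.44 mol% initiator, so this is a ceiling-temperature-type equilibrium”.

This flask gives 92.1% reacted and a dp of 412.

    free monomer + initiator → living end + monomer in chains (k = 0.0183 M⁻¹ s⁻¹)
    free monomer + living end → monomer in chains + living end, rate k2*[living end]*[free monomer] (k = 27.5 M⁻¹ s⁻¹)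
    monomer in chains + living end → free monomer + living end, rate k3*[living end] as long as [monomer in chains] is above zero (k = 4.34 s⁻¹)
    monomer in chains → over-reaction product (k = 1.56 × 10⁻⁵ s⁻¹)

Free monomer in this flask stands at 7.89% after 2.00 h, although over-reaction product has reached 9.75%. In the neighbouring flask, charged with 0.80 M at the same loading, the plateau level leaves 19.4% free, so I reckon 80.6% reacted. That flask gives 80.3% reacted, with 19.7% of its charge still free monomer after 2.00 h and a dp of 359.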